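Assumption: the stereocentre in the SMILES is read as (S) (OH > CH2Ar > CH2-alkyl > H), and methyl 3,5-dihydroxyphenylacetate is taken as a catalogue compound.

**Retrosynthetic overview**
1. Target 13 comes from 12 by one neutral hydrogenation that saturates the chain alkene and removes both O-benzyl groups; the acetate is placed beforehand on the only free OH (phenol 11).
2. C4–C14 of the chain come from cross-metathesis of homoallylic ether 8 with undec-1-ene.
3. Key disconnection: the C2–C3 bond, made by asymmetric allylboration of arylacetaldehyde 5, which also sets the single (S) stereocentre.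
4. 5 comes from methyl 3,5-dihydroxyphenylacetate 1 by mono-benzylation, MOM protection, reduction and oxidation; Bn/MOM differentiation of the two equivalent phenols is done at the start.
5. No ring is formed; the benzene ring is bought with 1.

**Route**

Step 1
Reactants: 1 methyl 2-(3,5-dihydroxyphenyl)acetate
Product: 2 methyl 2-[3-(benzyloxy)-5-hydroxyphenyl]acetate
Conditions: BnBr (0.9 equiv), K2CO3 (1.0 equiv), acetone, reflux; chromatography, recovered 1 recycled
Reagents that add atoms: benzyl bromide, BrCc1ccccc1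
Why: Williamson etherification of one of two equivalent phenols is statistical (about 40–45% of 2, with dibenzyl ether and unreacted 1 separated), which is tolerable as the first step on the cheapest material, and carbonate is too weak to enolise the ester.

Step 2
Reactants: 2 methyl 2-[3-(benzyloxy)-5-hydroxyphenyl]acetate
Product: 3 methyl 2-[3-(benzyloxy)-5-(methoxymethoxy)phenyl]acetate
Conditions: MOMCl, i-Pr2NEt, CH2Cl2, 0 °C → rt
Reagents that add atoms: chloromethyl methyl ether, COCCl
Why: O-alkylation of the phenol with an α-chloro ether (MOM protection) gives an acetal that is stable to hydride, base and Ru carbenes but is removed later by acid without touching benzyl ethers.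

Step 3
Reactants: 3 methyl 2-[3-(benzyloxy)-5-(methoxymethoxy)phenyl]acetate
Product: 4 2-[3-(benzyloxy)-5-(methoxymethoxy)phenyl]ethan-1-ol
Conditions: LiAlH4, THF, 0 °C; Fieser work-up
Reagents that add atoms: none
Why: LiAlH4 reduction of the ester to the primary alcohol is clean because the aryl ethers and the MOM acetal are inert to hydride.

Step 4
Reactants: 4 2-[3-(benzyloxy)-5-(methoxymethoxy)phenyl]ethan-1-ol
Product: 5 2-[3-(benzyloxy)-5-(methoxymethoxy)phenyl]acetaldehyde
Conditions: Dess–Martin periodinane, CH2Cl2, 0 °C → rt, 1 h; aq NaHCO3/Na2S2O3 work-up; crude used at once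
Reagents that add atoms: none
Why: Dess–Martin oxidation stops at the aldehyde under near-neutral, non-enolising conditions, which suits a sensitive arylacetaldehyde that is not stored.

Step 5
Reactants: 5 2-[3-(benzyloxy)-5-(methoxymethoxy)phenyl]acetaldehyde
Product: 7 (2S)-1-[3-(benzyloxy)-5-(methoxymethoxy)phenyl]pent-4-en-2-ol, via diisopinocampheylborinate ester 6 (not isolated)
Conditions: (–)-Ipc2BOMe [from (+)-α-pinene], allylMgBr, Et2O, 0 °C → rt; then 5, –78 °C, 2 h; then 3 M NaOH, 30% H2O2, 0 °C → rt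
Reagents that add atoms: allylmagnesium bromide, C=CC[Mg]Br
Why: Brown asymmetric allylboration proceeds through a closed chair Zimmerman–Traxler transition state in which the (1R,2S,3R,5R)-isopinocampheyl groups direct allyl to the Si face of the aldehyde, giving the (S)-carbinol because CH2Ar outranks allyl (typically ≥90% ee, checked by Mosher ester or chiral HPLC), and it is fast at –78 °C so the enolisable aldehyde is consumed before it self-condenses.

Step 6
Reactants: 7 (2S)-1-[3-(benzyloxy)-5-(methoxymethoxy)phenyl]pent-4-en-2-ol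
Product: 8 1-(benzyloxy)-3-[(2S)-2-(benzyloxy)pent-4-en-1-yl]-5-(methoxymethoxy)benzene
Conditions: NaH, BnBr, Bu4NI (cat.), THF/DMF, 0 °C → rt
Reagents that add atoms: benzyl bromide, BrCc1ccccc1
Why: Williamson etherification reacts at oxygen only, so the C–O stereocentre is untouched, and the resulting benzyl ether leaves in the final hydrogenation together with the phenolic one.

Step 7
Reactants: 8 1-(benzyloxy)-3-[(2S)-2-(benzyloxy)pent-4-en-1-yl]-5-(methoxymethoxy)benzene; 9 undec-1-ene (4 equiv)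
Product: 10 1-(benzyloxy)-3-[(2S,4E)-2-(benzyloxy)tetradec-4-en-1-yl]-5-(methoxymethoxy)benzene
Conditions: Grubbs II (5 mol %), 1,4-benzoquinone (10 mol %), CH2Cl2, 40 °C
Reagents that add atoms: none
Why: olefin cross-metathesis of two terminal alkenes is driven by the excess of the cheap partner and loss of ethylene, benzoquinone suppresses Ru–H chain-walking that would give chain-length homologues, and the E-major geometry is irrelevant because the alkene is hydrogenated in step 10.

Step 8
Reactants: 10 1-(benzyloxy)-3-[(2S,4E)-2-(benzyloxy)tetradec-4-en-1-yl]-5-(methoxymethoxy)benzene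
Product: 11 3-(benzyloxy)-5-[(2S,4E)-2-(benzyloxy)tetradec-4-en-1-yl]phenol
Conditions: conc. HCl (3 equiv), MeOH/THF 1:1, 45 °C
Reagents that add atoms: none
Why: acid-catalysed acetal cleavage transfers the MOM group to methanol as dimethoxymethane, while benzyl ethers, the isolated alkene and the stereocentre are inert to dilute acid.

Step 9
Reactants: 11 3-(benzyloxy)-5-[(2S,4E)-2-(benzyloxy)tetradec-4-en-1-yl]phenol
Product: 12 3-(benzyloxy)-5-[(2S,4E)-2-(benzyloxy)tetradec-4-en-1-yl]phenyl acetate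
Conditions: Ac2O, Et3N, DMAP (cat.), CH2Cl2, 0 °C → rt
Reagents that add atoms: acetic anhydride, CC(=O)OC(C)=O
Why: DMAP-catalysed acylation meets exactly one free hydroxyl, so the acetate is placed unambiguously on the intended phenol.

Step 10
Reactants: 12 3-(benzyloxy)-5-[(2S,4E)-2-(benzyloxy)tetradec-4-en-1-yl]phenyl acetate
Product: 13 3-hydroxy-5-[(2S)-2-hydroxytetradecyl]phenyl acetate
Conditions: H2 (1–3 atm), 10% Pd/C or Pd(OH)2/C, EtOAc, rt
Reagents that add atoms: none
Why: catalytic hydrogenation saturates the alkene and hydrogenolyses both O-benzyl groups in a neutral aprotic medium in which the aryl acetate neither transesterifies nor migrates, and the non-benzylic carbinol keeps its (S) configuration.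

**Compound list**
1 | methyl 2-(3,5-dihydroxyphenyl)acetate | COC(=O)Cc1cc(O)cc(O)c1 | starting material
2 | methyl 2-[3-(benzyloxy)-5-hydroxyphenyl]acetate | COC(=O)Cc1cc(O)cc(OCc2ccccc2)c1 | intermediate
3 | methyl 2-[3-(benzyloxy)-5-(methoxymethoxy)phenyl]acetate | COCOc1cc(CC(=O)OC)cc(OCc2ccccc2)c1 | intermediate
4 | 2-[3-(benzyloxy)-5-(methoxymethoxy)phenyl]ethan-1-ol | COCOc1cc(CCO)cc(OCc2ccccc2)c1 | intermediate
5 | 2-[3-(benzyloxy)-5-(methoxymethoxy)phenyl]acetaldehyde | COCOc1cc(CC=O)cc(OCc2ccccc2)c1 | intermediate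
6 | {[(2S)-1-[3-(benzyloxy)-5-(methoxymethoxy)phenyl]pent-4-en-2-yl]oxy}bis[(1R,2S,3R,5R)-2,6,6-trimethylbicyclo[3.1.1]heptan-3-yl]borane | C=CC[C@H](OB([C@@H]1C[C@@H]2C[C@H]([C@H]1C)C2(C)C)[C@@H]1C[C@@H]2C[C@H]([C@H]1C)C2(C)C)Cc1cc(OCOC)cc(OCc2ccccc2)c1 | intermediate (not isolated)
7 | (2S)-1-[3-(benzyloxy)-5-(methoxymethoxy)phenyl]pent-4-en-2-ol | C=CC[C@H](O)Cc1cc(OCOC)cc(OCc2ccccc2)c1 | intermediate
8 | 1-(benzyloxy)-3-[(2S)-2-(benzyloxy)pent-4-en-1-yl]-5-(methoxymethoxy)benzene | C=CC[C@H](OCc1ccccc1)Cc1cc(OCOC)cc(OCc2ccccc2)c1 | intermediate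
9 | undec-1-ene | CCCCCCCCCC=C | starting material
10 | 1-(benzyloxy)-3-[(2S,4E)-2-(benzyloxy)tetradec-4-en-1-yl]-5-(methoxymethoxy)benzene (E major, minor Z isomer carried along) | CCCCCCCCC/C=C/C[C@H](OCc1ccccc1)Cc1cc(OCOC)cc(OCc2ccccc2)c1 | intermediate
11 | 3-(benzyloxy)-5-[(2S,4E)-2-(benzyloxy)tetradec-4-en-1-yl]phenol | CCCCCCCCC/C=C/C[C@H](OCc1ccccc1)Cc1cc(O)cc(OCc2ccccc2)c1 | intermediate
12 | 3-(benzyloxy)-5-[(2S,4E)-2-(benzyloxy)tetradec-4-en-1-yl]phenyl acetate | CCCCCCCCC/C=C/C[C@H](OCc1ccccc1)Cc1cc(OC(C)=O)cc(OCc2ccccc2)c1 | intermediate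
13 | 3-hydroxy-5-[(2S)-2-hydroxytetradecyl]phenyl acetate | CCCCCCCCCCCC[C@H](O)Cc1cc(O)cc(OC(C)=O)c1 | target

**Totals**
Total step count: 10. Longest linear sequence: 10 steps (1 → 13); 9 is bought and enters in step 7.

**Three steps most likely to fail, with fallbacks**

Step 5 (the aldehyde 5 is enolisable and air-sensitive, and the ee depends on reagent quality). The fallback avoids 5 and sets the carbinol by a decarboxylative Claisen condensation followed by Noyori hydrogenation. It sets out from 3 and comes back at 8.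
- LiOH in THF/H2O gives 2-[3-(benzyloxy)-5-(methoxymethoxy)phenyl]acetic acid F1.
- CDI in THF converts it into 2-[3-(benzyloxy)-5-(methoxymethoxy)phenyl]-1-(1H-imidazol-1-yl)ethan-1-one F2, which is not isolated.
- F2 C-acylates magnesium ethyl malonate (potassium ethyl malonate, MgCl2, Et3N, MeCN/THF) to give the chelated 2-{[3-(benzyloxy)-5-(methoxymethoxy)phenyl]acetyl}-3-ethoxy-3-oxopropanoic acid F3, which loses CO2 on acidic work-up to give ethyl 4-[3-(benzyloxy)-5-(methoxymethoxy)phenyl]-3-oxobutanoate F4.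
- H2 (4–10 atm) with RuCl2[(R)-BINAP] in EtOH at 50 °C gives ethyl (3R)-4-[3-(benzyloxy)-5-(methoxymethoxy)phenyl]-3-hydroxybutanoate F5. The (3R) descriptor corresponds to the (S) carbinol of the target because CH2CO2Et outranks CH2Ar.
- Neutral benzylation with 2-benzyloxy-1-methylpyridinium triflate and MgO in PhCF3 at 85 °C (base would cause retro-aldol or elimination) gives ethyl (3R)-3-(benzyloxy)-4-[3-(benzyloxy)-5-(methoxymethoxy)phenyl]butanoate F6.
- DIBAL-H in CH2Cl2 at –78 °C gives (3R)-3-(benzyloxy)-4-[3-(benzyloxy)-5-(methoxymethoxy)phenyl]butanal F7.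
- Wittig methylenation (Ph3PCH3Br, KHMDS, THF, –78 → 0 °C) gives 8.

Step 7 (homodimerisation, incomplete conversion or chain-walking in the cross-metathesis). The fallback builds the chain by oxidative cleavage and Wittig olefination instead. It sets out from 8 and comes back at 13.
- OsO4 (cat.), NaIO4 and 2,6-lutidine in dioxane/H2O cleave the terminal alkene to (3R)-3-(benzyloxy)-4-[3-(benzyloxy)-5-(methoxymethoxy)phenyl]butanal F7, the aldehyde already described in the first fallback.
- Decyltriphenylphosphonium bromide and NaHMDS in THF (–78 → 0 °C) give 1-(benzyloxy)-3-[(2S,4Z)-2-(benzyloxy)tetradec-4-en-1-yl]-5-(methoxymethoxy)benzene F8.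
- The conditions of step 8 give 3-(benzyloxy)-5-[(2S,4Z)-2-(benzyloxy)tetradec-4-en-1-yl]phenol F9.
- The conditions of step 9 give 3-(benzyloxy)-5-[(2S,4Z)-2-(benzyloxy)tetradec-4-en-1-yl]phenyl acetate F10.
- The hydrogenation of step 10 erases the alkene geometry and gives 13.

Step 10 (the secondary alkyl benzyl ether may be slow to hydrogenolyse, and forcing risks the aryl acetate). The fallback splits the deprotection into a short hydrogenation and a Lewis-acid debenzylation. It sets out from 12 and comes back at 13.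
- A brief hydrogenation (Pd/C, EtOAc, 1 atm), stopped once the alkene is saturated and the phenolic benzyl group is gone, gives 3-[(2S)-2-(benzyloxy)tetradecyl]-5-hydroxyphenyl acetate F11.
- BCl3 (3 equiv) with pentamethylbenzene as cation scavenger in CH2Cl2 at –78 °C removes the remaining benzyl ether, conditions the aryl acetate is expected to survive, and gives 13.

**Further compounds**
F1 | step 5 | 2-[3-(benzyloxy)-5-(methoxymethoxy)phenyl]acetic acid | COCOc1cc(CC(O)=O)cc(OCc2ccccc2)c1
F2 | step 5 | 2-[3-(benzyloxy)-5-(methoxymethoxy)phenyl]-1-(1H-imidazol-1-yl)ethan-1-one | COCOc1cc(CC(=O)n2ccnc2)cc(OCc2ccccc2)c1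
F3 | step 5 | 2-{[3-(benzyloxy)-5-(methoxymethoxy)phenyl]acetyl}-3-ethoxy-3-oxopropanoic acid (magnesium chelate, not isolated) | CCOC(=O)C(C(O)=O)C(=O)Cc1cc(OCOC)cc(OCc2ccccc2)c1
F4 | step 5 | ethyl 4-[3-(benzyloxy)-5-(methoxymethoxy)phenyl]-3-oxobutanoate | CCOC(=O)CC(=O)Cc1cc(OCOC)cc(OCc2ccccc2)c1
F5 | step 5 | ethyl (3R)-4-[3-(benzyloxy)-5-(methoxymethoxy)phenyl]-3-hydroxybutanoate | CCOC(=O)C[C@H](O)Cc1cc(OCOC)cc(OCc2ccccc2)c1
F6 | step 5 | ethyl (3R)-3-(benzyloxy)-4-[3-(benzyloxy)-5-(methoxymethoxy)phenyl]butanoate | CCOC(=O)C[C@H](OCc1ccccc1)Cc1cc(OCOC)cc(OCc2ccccc2)c1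
F7 | step 5 | (3R)-3-(benzyloxy)-4-[3-(benzyloxy)-5-(methoxymethoxy)phenyl]butanal | O=CC[C@H](OCc1ccccc1)Cc1cc(OCOC)cc(OCc2ccccc2)c1
F8 | step 7 | 1-(benzyloxy)-3-[(2S,4Z)-2-(benzyloxy)tetradec-4-en-1-yl]-5-(methoxymethoxy)benzene | CCCCCCCCC/C=C\C[C@H](OCc1ccccc1)Cc1cc(OCOC)cc(OCc2ccccc2)c1
F9 | step 7 | 3-(benzyloxy)-5-[(2S,4Z)-2-(benzyloxy)tetradec-4-en-1-yl]phenol | CCCCCCCCC/C=C\C[C@H](OCc1ccccc1)Cc1cc(O)cc(OCc2ccccc2)c1
F10 | step 7 | 3-(benzyloxy)-5-[(2S,4Z)-2-(benzyloxy)tetradec-4-en-1-yl]phenyl acetate | CCCCCCCCC/C=C\C[C@H](OCc1ccccc1)Cc1cc(OC(C)=O)cc(OCc2ccccc2)c1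
F11 | step 10 | 3-[(2S)-2-(benzyloxy)tetradecyl]-5-hydroxyphenyl acetate | CCCCCCCCCCCC[C@H](OCc1ccccc1)Cc1cc(O)cc(OC(C)=O)c1
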